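**Strategy.** Drimane numbering is used (ring A = C1–C5 and C10; ring B = C5–C10; C11 on C9). The plan rests on cutting C4–C5. Because the quaternary C10 lies para to C7 in ring B, ring B can start as a mirror-symmetric cyclohexa-2,5-dienone whose β-carbons C5 and C9 are enantiotopic, with the C1–C4 isopropyl ketone chain on C10. One catalytic, enantioselective intramolecular Michael addition of C4 to C5 closes ring A, creates the C4 quaternary centre and sets C5 and C10 as a cis-decalin. The precursor is 4-methyl-4-(4-methyl-3-oxopentyl)cyclohexa-2,5-dienone. The surviving C7 enone later delivers the C8 methyl, C11 and the C7=C8 olefin.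

Key step: step 4

**Remarks on the chemistry**
- β is the face of ring B that carries the C10 methyl. The target SMILES encodes a cis-fused decalin (H5 and 10-CH3 both β) with H9 β and C11 α; the route is built for exactly this configuration, (5S,9R,10S), and no structure needed correcting.
- Tautomers and conjugate bases of numbered compounds (enols, enolates, alkoxides) and catalyst-bound species carry no number of their own.
- TRIP = 3,3′-bis(2,4,6-triisopropylphenyl)-1,1′-binaphthyl-2,2′-diyl hydrogen phosphate. The sense of induction in step 4 cannot be predicted with confidence; the catalyst enantiomer that gives 10 is to be fixed in the first experiment.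
- Et2NSiMe3, Bu3SnCH2I and TRIP are taken as catalogue reagents.

**Route**

Step 1
Reactants: 1 propanal; 2 4-methylpent-1-en-3-one
Product: 3 2,6-dimethyl-5-oxoheptanal (racemic)
Conditions: Et2NSiMe3 (20 mol %), MeCN, 60 °C, sealed vessel, 1 in twofold excess
Reagents that add atoms: none
Why: Amine-catalysed (enamine) Michael addition of an aldehyde to a vinyl ketone, run with excess propanal to suppress double addition; the new stereocentre is formed racemic, which is immaterial because this carbon becomes the prochiral C10 of 9.

Step 2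
Reactants: 3 2,6-dimethyl-5-oxoheptanal; 4 but-3-en-2-one
Product: 8 4-methyl-4-(4-methyl-3-oxopentyl)cyclohex-2-en-1-one (racemic), via enamine 5 (not isolated), via aminal 6 (not isolated), via keto aldehyde 7 (not isolated)
Conditions: pyrrolidine (1.2 eq), PhMe, reflux, Dean–Stark; then 4, 0 °C → rt; then 6 M HCl, rt
Reagents that add atoms: none
Why: Stork enamine Michael addition followed by acid hydrolysis and intramolecular aldol condensation (Robinson-type annulation of an α,α-disubstituted aldehyde): pyrrolidine condenses with the aldehyde in preference to the hindered isopropyl ketone, and only the methyl-ketone carbon can close a six-membered enone, so the racemic quaternary centre (future C10) is the sole outcome.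

Step 3
Reactants: 8 4-methyl-4-(4-methyl-3-oxopentyl)cyclohex-2-en-1-one
Product: 9 4-methyl-4-(4-methyl-3-oxopentyl)cyclohexa-2,5-dien-1-one (achiral)
Conditions: DDQ (1.5 eq), TsOH·H2O (cat.), 1,4-dioxane, reflux
Reagents that add atoms: none
Why: DDQ dehydrogenation of a 4,4-disubstituted cyclohexenone through its cross-conjugated dienol, whose hydride loss gives a hydroxyarenium-type cation that the saturated side-chain ketone cannot match, so only the ring is oxidised and the quaternary carbon blocks aromatisation; the stereocentre of 8 disappears as the ring becomes mirror-symmetric.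

Step 4
Reactants: 9 4-methyl-4-(4-methyl-3-oxopentyl)cyclohexa-2,5-dien-1-one
Product: 10 (5S,10R)-4,4,10-trimethyl-cis-Δ8(9)-octalin-3,7-dione
Conditions: TRIP (10 mol %, its enantiomer chosen to give 10), PhMe, 60 °C
Reagents that add atoms: none
Why: Proposed new method: the chiral phosphoric acid catalyses reversible enolisation of the side-chain ketone, and the tetrasubstituted C3=C4 enol adds through C4 to the β-carbon C5 of the acid-activated dienone while the catalyst bridges the enol O–H and the C7 carbonyl; tautomerisation of the resulting C7 dienol gives the enone. The closest known reaction types are the phosphoric-acid-catalysed desymmetrising oxa-Michael cyclisation of 4-substituted cyclohexadienones and phosphoric-acid enol catalysis, in which α-branched ketones add to enones through their more substituted enol. Ring A closes in a 6-exo-trig mode at the enone (6-(enolendo)-exo-trig for the enol), the only closure open to either enol of the ketone, since the C2 enol could form only a four-membered ring. The cis relationship of H5 and the C10 methyl is substrate-controlled, because the three-carbon tether anchored on C10 can reach C5 only on its own face. The absolute configuration at C5 and C10 is catalyst-controlled, since attack on C5 and attack on C9 pass through mirror-image chair arrangements that use opposite faces of the enol and that the chiral phosphate pocket must tell apart. The step therefore needs only discrimination of the two enantiotopic enone arms; regio- and diastereoselectivity are secured by tether length and anchoring, C4 carries two identical methyls so no further stereocentre arises, and the acidic medium avoids the base-mediated retro-Michael pathway that could erode enantiopurity.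

Step 5
Reactants: 10 (5S,10R)-4,4,10-trimethyl-cis-Δ8(9)-octalin-3,7-dione
Product: 11 3,3-(ethylenedioxy)-4,4,10-trimethyl-cis-Δ8(9)-octalin-7-one
Conditions: HOCH2CH2OH (3 eq), TsOH·H2O (cat.), PhH, reflux, Dean–Stark
Reagents that add atoms: ethylene glycol, OCCO
Why: Chemoselective acid-catalysed acetalisation of the saturated C3 ketone (as in the selective protection of the Wieland–Miescher ketone), the C7 enone being deactivated by conjugation and lacking the γ-hydrogen (C10 is quaternary) through which enones normally ketalise; no stereocentre is touched.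

Step 6
Reactants: 11 3,3-(ethylenedioxy)-4,4,10-trimethyl-cis-Δ8(9)-octalin-7-one
Product: 12 3,3-(ethylenedioxy)-8-iodo-4,4,10-trimethyl-cis-Δ8(9)-octalin-7-one
Conditions: I2 (2 eq), pyridine/CH2Cl2 1:1, 0 °C → rt
Reagents that add atoms: iodine, II
Why: α-Iodination of a cyclic enone by the iodine/pyridine addition–elimination sequence (Baylis–Hillman-type), which works on 4,4-disubstituted cyclohexenones; the basic medium leaves the dioxolane intact.

Step 7
Reactants: 12 3,3-(ethylenedioxy)-8-iodo-4,4,10-trimethyl-cis-Δ8(9)-octalin-7-one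
Product: 13 3,3-(ethylenedioxy)-4,4,8,10-tetramethyl-cis-Δ8(9)-octalin-7-one
Conditions: Me4Sn (2 eq), PdCl2(PhCN)2 (5 mol %), AsPh3 (10 mol %), CuI (10 mol %), NMP, 80 °C
Reagents that add atoms: tetramethylstannane, C[Sn](C)(C)C
Why: Stille cross-coupling of an α-iodoenone with tetramethylstannane under copper-assisted conditions, a standard route to α-methyl enones that tolerates the acetal.

Step 8
Reactants: 13 3,3-(ethylenedioxy)-4,4,8,10-tetramethyl-cis-Δ8(9)-octalin-7-one
Product: 14 3,3-(ethylenedioxy)-4,4,8,10-tetramethyl-cis-Δ8(9)-octalin-7α-ol (OH trans to the C10 methyl)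
Conditions: NaBH4, CeCl3·7H2O, MeOH, −78 → −20 °C
Reagents that add atoms: none
Why: Luche 1,2-reduction of the enone: C4 with its geminal methyls sits on the concave α face of ring B in a 1,3-relationship to C7, so hydride should enter from the convex β face and set the 7α-alcohol.

Step 9
Reactants: 14 3,3-(ethylenedioxy)-4,4,8,10-tetramethyl-cis-Δ8(9)-octalin-7α-ol
Product: 15 7α-[(tributylstannyl)methoxy]-3,3-(ethylenedioxy)-4,4,8,10-tetramethyl-cis-Δ8(9)-octalin
Conditions: KH (1.3 eq), THF, 0 °C; Bu3SnCH2I (1.2 eq), 18-crown-6 (cat.), 0 °C → rt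
Reagents that add atoms: tributyl(iodomethyl)stannane, CCCC[Sn](CCCC)(CCCC)CI
Why: Williamson etherification of the potassium alkoxide with the SN2-reactive iodomethylstannane, the standard preparation of Wittig–Still precursors; the C7 configuration is retained because only the O–H bond reacts.

Step 10
Reactants: 15 7α-[(tributylstannyl)methoxy]-3,3-(ethylenedioxy)-4,4,8,10-tetramethyl-cis-Δ8(9)-octalin
Product: 17 [3,3-(ethylenedioxy)-4,4,8,10-tetramethyl-cis-Δ7-octalin-9α-yl]methanol, via lithiomethyl ether 16 (not isolated)
Conditions: n-BuLi (1.3 eq), THF, −78 → −20 °C; aq. NH4Cl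
Reagents that add atoms: none
Why: Wittig–Still [2,3]-sigmatropic rearrangement: tin–lithium exchange gives the oxymethyl-lithium, which bonds to C9 suprafacially on the α face that carries the C7–O bond, so the C7 configuration is transferred to C9 (C11 α, trans to the C10 methyl) while the double bond moves to C7=C8.

Step 11
Reactants: 17 [3,3-(ethylenedioxy)-4,4,8,10-tetramethyl-cis-Δ7-octalin-9α-yl]methanol; 18 umbelliferone (7-hydroxy-2H-chromen-2-one)
Product: 19 7-{[3,3-(ethylenedioxy)-4,4,8,10-tetramethyl-cis-Δ7-octalin-9α-yl]methoxy}-2H-chromen-2-one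
Conditions: PPh3 (1.5 eq), DIAD (1.5 eq), THF, 0 °C → rt
Reagents that add atoms: none
Why: Mitsunobu etherification of a primary alcohol with an acidic phenol (umbelliferone, pKa about 8); C11 is not stereogenic and the lactone, olefin and acetal are inert to the redox pair.

Step 12
Reactants: 19 7-{[3,3-(ethylenedioxy)-4,4,8,10-tetramethyl-cis-Δ7-octalin-9α-yl]methoxy}-2H-chromen-2-one
Product: 20 7-{[(1R,4aS,8aS)-2,5,5,8a-tetramethyl-6-oxo-1,4,4a,5,6,7,8,8a-octahydronaphthalen-1-yl]methoxy}-2H-chromen-2-one (target; drimane numbering 5S,9R,10S)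
Conditions: 2 M HCl, THF, rt
Reagents that add atoms: water, O
Why: Acid-catalysed hydrolysis of the dioxolane, helped by relief of strain next to the geminal methyls; dilute acid at room temperature should not move the trisubstituted olefin, cleave the aryl ether or epimerise C9, which has no adjacent carbonyl.

**Compound list**
1 | propanal | CCC=O | starting material
2 | 4-methylpent-1-en-3-one | CC(C)C(=O)C=C | starting material
3 | 2,6-dimethyl-5-oxoheptanal (racemic) | CC(C)C(=O)CCC(C)C=O | intermediate
4 | but-3-en-2-one | CC(=O)C=C | starting material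
5 | 2,6-dimethyl-7-(pyrrolidin-1-yl)hept-6-en-3-one (E/Z mixture) | CC(C)C(=O)CCC(C)=CN1CCCC1 | intermediate (not isolated)
6 | 4-methyl-1-[3,6-dimethyl-2-(pyrrolidin-1-yl)-3,4-dihydro-2H-pyran-3-yl]pentan-3-one (diastereomer mixture) | CC1=CCC(C)(CCC(=O)C(C)C)C(N2CCCC2)O1 | intermediate (not isolated)
7 | 2,6-dimethyl-5-oxo-2-(3-oxobutyl)heptanal (racemic) | CC(C)C(=O)CCC(C)(CCC(C)=O)C=O | intermediate (not isolated)
8 | 4-methyl-4-(4-methyl-3-oxopentyl)cyclohex-2-en-1-one (racemic) | CC(C)C(=O)CCC1(C)CCC(=O)C=C1 | intermediate
9 | 4-methyl-4-(4-methyl-3-oxopentyl)cyclohexa-2,5-dien-1-one | CC(C)C(=O)CCC1(C)C=CC(=O)C=C1 | intermediate (key-step precursor)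
10 | (5S,10R)-4,4,10-trimethyl-cis-Δ8(9)-octalin-3,7-dione = (4aR,8aS)-4a,8,8-trimethyl-4a,5,6,8a-tetrahydronaphthalene-2,7(1H,8H)-dione | O=C1C[C@@H]2C(C)(C)C(=O)CC[C@]2(C)C=C1 | intermediate (key-step product)
11 | 3,3-(ethylenedioxy)-4,4,10-trimethyl-cis-Δ8(9)-octalin-7-one | O=C1C[C@@H]2C(C)(C)C3(OCCO3)CC[C@]2(C)C=C1 | intermediate
12 | 3,3-(ethylenedioxy)-8-iodo-4,4,10-trimethyl-cis-Δ8(9)-octalin-7-one | O=C1C[C@@H]2C(C)(C)C3(OCCO3)CC[C@]2(C)C=C1I | intermediate
13 | 3,3-(ethylenedioxy)-4,4,8,10-tetramethyl-cis-Δ8(9)-octalin-7-one | O=C1C[C@@H]2C(C)(C)C3(OCCO3)CC[C@]2(C)C=C1C | intermediate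
14 | 3,3-(ethylenedioxy)-4,4,8,10-tetramethyl-cis-Δ8(9)-octalin-7α-ol | O[C@@H]1C[C@@H]2C(C)(C)C3(OCCO3)CC[C@]2(C)C=C1C | intermediate
15 | 7α-[(tributylstannyl)methoxy]-3,3-(ethylenedioxy)-4,4,8,10-tetramethyl-cis-Δ8(9)-octalin | CCCC[Sn](CCCC)(CCCC)CO[C@@H]1C[C@@H]2C(C)(C)C3(OCCO3)CC[C@]2(C)C=C1C | intermediate
16 | 7α-(lithiomethoxy)-3,3-(ethylenedioxy)-4,4,8,10-tetramethyl-cis-Δ8(9)-octalin | [Li]CO[C@@H]1C[C@@H]2C(C)(C)C3(OCCO3)CC[C@]2(C)C=C1C | intermediate (not isolated)
17 | [3,3-(ethylenedioxy)-4,4,8,10-tetramethyl-cis-Δ7-octalin-9α-yl]methanol (5S,9R,10S) | CC1=CC[C@@H]2C(C)(C)C3(OCCO3)CC[C@]2(C)[C@@H]1CO | intermediate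
18 | umbelliferone (7-hydroxy-2H-chromen-2-one) | O=c1ccc2ccc(O)cc2o1 | starting material
19 | 7-{[3,3-(ethylenedioxy)-4,4,8,10-tetramethyl-cis-Δ7-octalin-9α-yl]methoxy}-2H-chromen-2-one | CC1=CC[C@@H]2C(C)(C)C3(OCCO3)CC[C@]2(C)[C@@H]1COc1ccc2ccc(=O)oc2c1 | intermediate
20 | 7-{[(1R,4aS,8aS)-2,5,5,8a-tetramethyl-6-oxo-1,4,4a,5,6,7,8,8a-octahydronaphthalen-1-yl]methoxy}-2H-chromen-2-one | CC1=CC[C@@H]2C(C)(C)C(=O)CC[C@]2(C)[C@@H]1COc1ccc2ccc(=O)oc2c1 | target

**Step count.** Total: 12 steps. Longest linear sequence: 12 steps (1 and 2 to 20); 4 and 18 enter as purchased materials.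

**Steps most likely to fail**

Step 4 (the new method). Enolisation of the unactivated ketone by the weak chiral acid may be too slow, or the catalyst may distinguish the two enone arms poorly, leaving conversion or enantiomeric purity low. The fallback uses known chemistry and sets out from 9. t-BuOK (0.3 eq) in t-BuOH/THF at rt closes ring A by ordinary base-mediated intramolecular Michael addition of the equilibrating potassium enolate. The tether again enforces the cis fusion, but 10 is formed as the racemate, that is, together with its mirror image (5R,10S)-4,4,10-trimethyl-cis-Δ8(9)-octalin-3,7-dione F1. Preparative chromatography on a chiral stationary phase (amylose tris(3,5-dimethylphenylcarbamate), supercritical CO2/MeOH) removes F1, and the route is rejoined at 10.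

Step 10. The oxymethyl-lithium has to reach C9 across the concave α face, syn to C4. If that is slow, [1,2]-shift or protonation of the carbanion may take over. The fallback sets out from 14 and bypasses 15 and 16. Heating 14 with Me2NCH(OMe)2 in xylene at 140 °C (Büchi-type [2,3]-rearrangement of the alkoxy(amino)carbene) gives the one-carbon homologue 3,3-(ethylenedioxy)-N,N,4,4,8,10-hexamethyl-cis-Δ7-octalin-9α-carboxamide F2. The transfer is suprafacial as before, but runs under neutral thermal conditions with no organolithium. LiEt3BH in THF (0 °C → rt) then reduces the tertiary amide to the primary alcohol, and the route is rejoined at 17.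

Step 8. Hydride delivery may show poor or reversed facial selectivity if ring B reacts through a conformer in which C4 no longer screens the α face. The fallback sets out from 13. The 7β-epimer 3,3-(ethylenedioxy)-4,4,8,10-tetramethyl-cis-Δ8(9)-octalin-7β-ol F3, obtained from the same reduction and separated, is inverted by Mitsunobu esterification (4-nitrobenzoic acid, PPh3, DIAD, PhMe, 0 °C → rt) to 3,3-(ethylenedioxy)-4,4,8,10-tetramethyl-cis-Δ8(9)-octalin-7α-yl 4-nitrobenzoate F4. Methanolysis (K2CO3, MeOH, rt) returns the route at 14.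

**Further compounds**
F1 | step 4 | (5R,10S)-4,4,10-trimethyl-cis-Δ8(9)-octalin-3,7-dione (enantiomer of 10) | O=C1C[C@H]2C(C)(C)C(=O)CC[C@@]2(C)C=C1
F2 | step 10 | 3,3-(ethylenedioxy)-N,N,4,4,8,10-hexamethyl-cis-Δ7-octalin-9α-carboxamide | CC1=CC[C@@H]2C(C)(C)C3(OCCO3)CC[C@]2(C)[C@@H]1C(=O)N(C)C
F3 | step 8 | 3,3-(ethylenedioxy)-4,4,8,10-tetramethyl-cis-Δ8(9)-octalin-7β-ol | O[C@H]1C[C@@H]2C(C)(C)C3(OCCO3)CC[C@]2(C)C=C1C
F4 | step 8 | 3,3-(ethylenedioxy)-4,4,8,10-tetramethyl-cis-Δ8(9)-octalin-7α-yl 4-nitrobenzoate | O=C(O[C@@H]1C[C@@H]2C(C)(C)C3(OCCO3)CC[C@]2(C)C=C1C)c1ccc(cc1)[N+](=O)[O-]
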